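Each flask holds 0.10 M of electrophile, the limiting reagent against 1.20 equiv of nucleophile. The free base varies, and the earlier runs span 0.34 equiv to 1.1 equiv of it.

in all of them: electrophile 0.10 M

| charge | nucleophile | free base | remark | time |
|---|---|---|---|---|
| blue | 1.2 equiv | 0.34 equiv | run made earlier |  |
| violet | 1.2 equiv | 0.62 equiv | run made earlier |  |
| grey | 1.2 equiv | 1.1 equiv | run made earlier |  |
| winter | 1.20 equiv | 0.600 equiv |  | 80 min |
| autumn | 1.20 equiv | 1.20 equiv |  | 80 min |
| dawn | 1.20 equiv | 0.300 equiv |  | 80 min |

- blue (time / min: electrophile / %, target / %): 5.00: 97.3, 0.8; 8.00: 96.3, 5.0; 15.0: 94.6, 7.0; 30.0: 88.9, 9.5; 60.0: 77.8, 16.9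
- violet (time / min: electrophile / %, target / %): 12.0: 95.9, 4.8; 25.0: 88.7, 9.1; 30.0: 88.5, 12.5; 50.0: 80.2, 15.7; 60.0: 76.7, 16.1
- grey (time / min: electrophile / %, target / %): 12.0: 93.4, 5.9; 25.0: 89.7, 10.2; 30.0: 89.0, 13.5; 50.0: 81.4, 16.1; 60.0: 78.0, 16.2

(readings scatter by 1 percentage point)



- part of the electrophile that has reacted at the end, winter
- part of the electrophile that has reacted at the end, autumn
- part of the electrophile that has reacted at the end, dawn
- what raising the equivalents of free base from its lowest to its highest value here does to the part of the electrophile that has reacted (changes below 5 percentage points count as none) (no change / it rises / it falls)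

In the first instants, electrophile lost appears as target: violet at 12.0 min reads 95.9% left and 4.8% of target, a balance within the scatter of 1 percentage point. In the middle the loss runs steadily, and at 30.0 min the three runs read 88.9%, 88.5% and 89.0%. By 60.0 min they read 77.8%, 76.7% and 78.0%, in the order of rising free base, so the readings show no effect of free base beyond their scatter. A gap has opened by then: on average 6.1 points of the charge is in neither electrophile nor target, so something else is forming.

Pooled, the last readings give 0.00425 min⁻¹. This is the loss constant k_L: the logarithm of c(electrophile) charged over c(electrophile) left, per minute, read at 1.20 equiv of nucleophile. The middle readings give 0.00396 min⁻¹, so the constant holds roughly along the run. At the end, 80 min of this loss gives 28.8% reacted in each flask. Were free base spent one for one with electrophile lost, dawn's 0.300 equiv would barely cover that, so dawn is the flask to watch.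

The forecast gives 29% for winter, 29% for autumn, 28.5% for dawn and no change, taking the rate as “zero order in free base, at least while some remains”.

The flasks end at 29.1% in winter, 29.1% in autumn and 29.0% in dawn: no change, with 0.075 points between lowest and highest free base.

    electrophile + nucleophile → acid set free + target (k = 2.30 L mol⁻¹ h⁻¹)
    nucleophile + acid set free ⇌ protonated nucleophile, settled at all times (K = 880 L mol⁻¹)
    acid set free + free base ⇌ salt of the base (K = 3.10 × 10⁵ L mol⁻¹, k = 52.0 L mol⁻¹ h⁻¹)
    electrophile + target → side product (k = 3.70 L mol⁻¹ h⁻¹)

At 80.0 min in autumn, the electrophile is used 2.3 times as fast by the nucleophile as by the target, and that flask holds 19.6% of target and 9.54% of side product. Free base stands there at 98.8% of its charge, and its reaction with the acid set free makes no difference to the answer. The 28.8% reckoned from k_L lies below autumn's 29.1%. Autumn's answer has moved by 5 points at 0.963 equiv or at 1.45 equiv of nucleophile, so a run there would stand that far from the forecast. Taken in proportion to the nucleophile, at the 0.480 equiv of a neighbour of autumn, k_L gives 12.7%, and that flask ends at 12.9%.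

(The runs are simulated on assumed constants.)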